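**Plan**
- Retrosynthesis: the O-protecting groups and acetals come off last. C2 is traced to an equilibration and C3–H/C4–H to hydrogenation of a 2H-chromene. The pyran ring is then cut at C4–C4a and O1–C2, and the enal at its C=C bond and at the aryl–CHO bonds.
- Enabling feature: ring A is an acylphloroglucinol, so C4a and the oxygen on C8a behave like the carbon and oxygen ends of a 1,3-dicarbonyl; C4–C3(isopropyl)–C2(ring B) is the chain of an α-isopropylcinnamaldehyde.
- Forward: ring B is built from 1,3,5-trimethoxybenzene (two formyls masked as dioxane acetals, a third condensed with isovaleraldehyde) and ring A from phloroglucinol. The pyran ring, the only ring made, closes in a Knoevenagel/oxa-6π cascade.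
- Stereochemistry: C3 (S) comes from iridium-catalysed asymmetric hydrogenation of C3=C4 under catalyst control. C2 (R) follows by acid-mediated equilibration to the 2,3-trans chroman, run with both ring A phenols benzylated so that only O1 can re-close.

Key step: step 6

Assumption: the 2,3-trans arrangement of aryl and isopropyl is taken to be the more stable C2 epimer of the chroman, so equilibration at C2 in the (3S) series converges on (2R,3S).

Abbreviation: Ar = 3,5-bis(5,5-dimethyl-1,3-dioxan-2-yl)-2,4,6-trimethoxyphenyl.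

**Route**

Step 1
Reactants: 1 phloroglucinol; 2 isovaleryl chloride
Product: 3 phlorisovalerophenone [1-(2,4,6-trihydroxyphenyl)-3-methylbutan-1-one]
Conditions: AlCl3 (3 equiv), CH2Cl2–PhNO2, 0 → 40 °C; aq. HCl
Reagents that add atoms: none
Why: Friedel–Crafts C-acylation of phloroglucinol, in which the first acyl group deactivates the ring so that mono-acylation is expected.

Step 2
Reactants: 4 1,3,5-trimethoxybenzene
Product: 7 2,4,6-trimethoxybenzene-1,3-dicarbaldehyde, via mono(chloromethoxymethyl)arene 5 (not isolated), via bis(chloromethoxymethyl)arene 6 (not isolated)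
Conditions: Cl2CHOMe (4 equiv), TiCl4 (5 equiv), CH2Cl2, −10 °C → rt; ice/H2O
Reagents that add atoms: dichloromethyl methyl ether, COC(Cl)Cl; water, O
Why: Rieche formylation, in which the ring activated by three methoxy groups should accept two formyl equivalents before deactivation stops the reaction and hydrolysis releases the dialdehyde.

Step 3
Reactants: 7 2,4,6-trimethoxybenzene-1,3-dicarbaldehyde
Product: 8 2,2'-(2,4,6-trimethoxy-1,3-phenylene)bis(5,5-dimethyl-1,3-dioxane)
Conditions: 2,2-dimethylpropane-1,3-diol (3 equiv), TsOH·H2O (5 mol%), PhMe, reflux, Dean–Stark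
Reagents that add atoms: 2,2-dimethylpropane-1,3-diol, CC(C)(CO)CO
Why: acid-catalysed acetalisation driven by azeotropic water removal, giving neopentyl acetals that tolerate butyllithium, hydroxide and amine salts in the following steps.

Step 4
Reactants: 8 2,2'-(2,4,6-trimethoxy-1,3-phenylene)bis(5,5-dimethyl-1,3-dioxane)
Product: 10 3,5-bis(5,5-dimethyl-1,3-dioxan-2-yl)-2,4,6-trimethoxybenzaldehyde (ArCHO), via aryllithium 9 (not isolated)
Conditions: n-BuLi (1.3 equiv), TMEDA, THF, 0 °C; DMF, −78 °C → rt; H2O
Reagents that add atoms: N,N-dimethylformamide, CN(C)C=O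
Why: directed ortho-metalation of the only aromatic C–H, which is flanked by two methoxy groups, followed by formylation of the aryllithium with DMF.

Step 5
Reactants: 10 ArCHO; 11 isovaleraldehyde
Product: 13 (2E)-2-(Ar-methylidene)-3-methylbutanal, via aldol adduct 12 (not isolated)
Conditions: 11 (3 equiv, slow addition), KOH, MeOH, 45 °C
Reagents that add atoms: none
Why: Claisen–Schmidt-type crossed aldol condensation in which 10 cannot enolise, slow addition of 11 limits its self-condensation, and E1cB dehydration should give the E enal (either alkene isomer serves in step 6).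

Step 6
Reactants: 3 phlorisovalerophenone; 13 (2E)-2-(Ar-methylidene)-3-methylbutanal
Product: 15 racemic 1-[2-Ar-5,7-dihydroxy-3-(propan-2-yl)-2H-chromen-6-yl]-3-methylbutan-1-one, via ortho-quinone methide 14 (not isolated)
Conditions: ethylenediammonium diacetate (20 mol%), PhMe–1,4-dioxane, 90 °C, 4 Å MS
Reagents that add atoms: none
Why: The diammonium acetate turns enal 13 into its iminium ion, the free ring carbon of 3 flanked by two hydroxyls (the future C4a) adds to the iminium carbon, and loss of the amine gives ortho-quinone methide 14, a 1-oxatriene ending in the former enal alkene. Thermal disrotatory oxa-6π electrocyclisation of 14 forms O1–C2, closes the 2H-pyran ring and restores the aromatic ring, as in the established Knoevenagel/oxa-6π chromene annulation of phloroglucinols and resorcinols with enals. C2 is the only new stereocentre and nothing controls it, so 15 is racemic by intent and C2 is corrected in step 9 after C3 has been set. The step needs closure through the oxygen para to the ketone (6-acyl chromene) and not through an ortho oxygen (8-acyl isomer); the ketone should secure this by holding an ortho hydroxyl in a hydrogen-bonded chelate so that the quinone methide carbonyl develops at the free, most acidic para oxygen, the preference shown by 2,4-dihydroxyaryl ketones. It also needs 1,2- rather than 1,4-attack on the iminium ion, which the β-carbon, shielded by the α-isopropyl group and the di-ortho-substituted aryl ring, should enforce. The enal geometry is of no consequence because both alkene isomers of 14 close to the same product, and the buffered medium should leave the cyclic acetals intact.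

Step 7
Reactants: 15 racemic 1-[2-Ar-5,7-dihydroxy-3-(propan-2-yl)-2H-chromen-6-yl]-3-methylbutan-1-one
Product: 16 racemic 1-[5,7-bis(benzyloxy)-2-Ar-3-(propan-2-yl)-2H-chromen-6-yl]-3-methylbutan-1-one
Conditions: BnBr (2.5 equiv), K2CO3 (3 equiv), DMF, 50 °C
Reagents that add atoms: benzyl bromide, BrCc1ccccc1
Why: Williamson etherification of both ring A phenols, which removes acidic hydroxyls before the hydrogenation and leaves O1 as the only ring A oxygen able to re-close in step 9.

Step 8
Reactants: 16 racemic 1-[5,7-bis(benzyloxy)-2-Ar-3-(propan-2-yl)-2H-chromen-6-yl]-3-methylbutan-1-one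
Product: 17 1-[(3S)-5,7-bis(benzyloxy)-2-Ar-3-(propan-2-yl)-3,4-dihydro-2H-chromen-6-yl]-3-methylbutan-1-one as both C2 epimers
Conditions: [Ir(cod)(L*)]BArF (3 mol%; L* = ThrePHOX-type phosphinite–oxazoline, antipode chosen to give 3S), H2 (50 bar), CH2Cl2, rt
Reagents that add atoms: none
Why: iridium–N,P-catalysed asymmetric hydrogenation of a trisubstituted cyclic aryl alkene (the 3-substituted 2H-chromene class), in which the chiral catalyst is expected to choose the C3 face in both C2 enantiomers of 16, so that C3 is set as S by catalyst control and C2 is left as a mixture for step 9.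

Step 9
Reactants: 17 1-[(3S)-5,7-bis(benzyloxy)-2-Ar-3-(propan-2-yl)-3,4-dihydro-2H-chromen-6-yl]-3-methylbutan-1-one as both C2 epimers
Product: 19 5-[(2R,3S)-5,7-bis(benzyloxy)-6-(3-methylbutanoyl)-3-(propan-2-yl)-3,4-dihydro-2H-chromen-2-yl]-2,4,6-trimethoxybenzene-1,3-dicarbaldehyde, via trans bis-acetal 18 (not isolated)
Conditions: BF3·OEt2 (0.5 equiv), CH2Cl2, −20 → 0 °C; then 2 M aq. HCl, THF, rt
Reagents that add atoms: water, O
Why: reversible Lewis-acid ionisation of the benzylic C2–O1 ether bond (SN1-type epimerisation, the way cis-2-aryl-2,3-dihydrobenzofurans and flavans are equilibrated to their trans isomers) should let both C2 epimers re-close through O1 to the more stable 2,3-trans chroman (2R for 3S) without touching C3, after which aqueous acid hydrolyses both dioxane acetals.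

Step 10
Reactants: 19 5-[(2R,3S)-5,7-bis(benzyloxy)-6-(3-methylbutanoyl)-3-(propan-2-yl)-3,4-dihydro-2H-chromen-2-yl]-2,4,6-trimethoxybenzene-1,3-dicarbaldehyde
Product: 20 5-[(2R,3S)-5,7-dihydroxy-6-(3-methylbutanoyl)-3-(propan-2-yl)-3,4-dihydro-2H-chromen-2-yl]-2,4,6-trihydroxybenzene-1,3-dicarbaldehyde
Conditions: BCl3 (10 equiv), C6HMe5 (6 equiv), CH2Cl2, −78 → 0 °C; MeOH, then H2O
Reagents that add atoms: none
Why: boron trichloride ether cleavage, in which the benzyl ethers fall first (benzyl cation trapped by pentamethylbenzene) and the three hindered methoxy groups ortho to formyl follow by chelation-assisted demethylation, while the boron-chelated ring B should be too electron-poor to ionise C2–O1, so both stereocentres are kept.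

**Compound list**

1 | phloroglucinol | Oc1cc(O)cc(O)c1 | starting material
2 | isovaleryl chloride | CC(C)CC(=O)Cl | starting material
3 | phlorisovalerophenone, 1-(2,4,6-trihydroxyphenyl)-3-methylbutan-1-one | CC(C)CC(=O)c1c(O)cc(O)cc1O | intermediate
4 | 1,3,5-trimethoxybenzene | COc1cc(OC)cc(OC)c1 | starting material
5 | 2-[chloro(methoxy)methyl]-1,3,5-trimethoxybenzene (not isolated) | COC(Cl)c1c(OC)cc(OC)cc1OC | intermediate
6 | 2,4-bis[chloro(methoxy)methyl]-1,3,5-trimethoxybenzene (not isolated) | COC(Cl)c1c(OC)cc(OC)c(C(Cl)OC)c1OC | intermediate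
7 | 2,4,6-trimethoxybenzene-1,3-dicarbaldehyde | COc1cc(OC)c(C=O)c(OC)c1C=O | intermediate
8 | 2,2'-(2,4,6-trimethoxy-1,3-phenylene)bis(5,5-dimethyl-1,3-dioxane) | COc1cc(OC)c(C2OCC(C)(C)CO2)c(OC)c1C1OCC(C)(C)CO1 | intermediate
9 | [3,5-bis(5,5-dimethyl-1,3-dioxan-2-yl)-2,4,6-trimethoxyphenyl]lithium (not isolated) | [Li]c1c(OC)c(C2OCC(C)(C)CO2)c(OC)c(C2OCC(C)(C)CO2)c1OC | intermediate
10 | 3,5-bis(5,5-dimethyl-1,3-dioxan-2-yl)-2,4,6-trimethoxybenzaldehyde | O=Cc1c(OC)c(C2OCC(C)(C)CO2)c(OC)c(C2OCC(C)(C)CO2)c1OC | intermediate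
11 | isovaleraldehyde | CC(C)CC=O | starting material
12 | 2-[Ar(hydroxy)methyl]-3-methylbutanal, diastereomer mixture (not isolated) | CC(C)C(C=O)C(O)c1c(OC)c(C2OCC(C)(C)CO2)c(OC)c(C2OCC(C)(C)CO2)c1OC | intermediate
13 | (2E)-2-{[3,5-bis(5,5-dimethyl-1,3-dioxan-2-yl)-2,4,6-trimethoxyphenyl]methylidene}-3-methylbutanal | O=C/C(C(C)C)=C/c1c(OC)c(C2OCC(C)(C)CO2)c(OC)c(C2OCC(C)(C)CO2)c1OC | intermediate
14 | ortho-quinone methide (1-oxatriene) from C-condensation of 3 with 13, alkene geometry undefined (not isolated) | CC(C)CC(=O)C1=C(O)C(=CC(C(C)C)=Cc2c(OC)c(C3OCC(C)(C)CO3)c(OC)c(C3OCC(C)(C)CO3)c2OC)C(=O)C=C1O | intermediate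
15 | racemic 1-[2-Ar-5,7-dihydroxy-3-(propan-2-yl)-2H-chromen-6-yl]-3-methylbutan-1-one | CC(C)CC(=O)c1c(O)cc2c(c1O)C=C(C(C)C)C(c1c(OC)c(C3OCC(C)(C)CO3)c(OC)c(C3OCC(C)(C)CO3)c1OC)O2 | intermediate
16 | racemic 1-[5,7-bis(benzyloxy)-2-Ar-3-(propan-2-yl)-2H-chromen-6-yl]-3-methylbutan-1-one | CC(C)CC(=O)c1c(OCc3ccccc3)cc2c(c1OCc1ccccc1)C=C(C(C)C)C(c1c(OC)c(C3OCC(C)(C)CO3)c(OC)c(C3OCC(C)(C)CO3)c1OC)O2 | intermediate
17 | 1-[(3S)-5,7-bis(benzyloxy)-2-Ar-3-(propan-2-yl)-3,4-dihydro-2H-chromen-6-yl]-3-methylbutan-1-one, both C2 epimers | CC(C)CC(=O)c1c(OCc3ccccc3)cc2c(c1OCc1ccccc1)C[C@@H](C(C)C)C(c1c(OC)c(C3OCC(C)(C)CO3)c(OC)c(C3OCC(C)(C)CO3)c1OC)O2 | intermediate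
18 | (2R,3S)-trans isomer of 17 (not isolated) | CC(C)CC(=O)c1c(OCc3ccccc3)cc2c(c1OCc1ccccc1)C[C@@H](C(C)C)[C@H](c1c(OC)c(C3OCC(C)(C)CO3)c(OC)c(C3OCC(C)(C)CO3)c1OC)O2 | intermediate
19 | 5-[(2R,3S)-5,7-bis(benzyloxy)-6-(3-methylbutanoyl)-3-(propan-2-yl)-3,4-dihydro-2H-chromen-2-yl]-2,4,6-trimethoxybenzene-1,3-dicarbaldehyde | CC(C)CC(=O)c1c(OCc3ccccc3)cc2c(c1OCc1ccccc1)C[C@@H](C(C)C)[C@H](c1c(OC)c(C=O)c(OC)c(C=O)c1OC)O2 | intermediate
20 | 5-[(2R,3S)-5,7-dihydroxy-6-(3-methylbutanoyl)-3-(propan-2-yl)-3,4-dihydro-2H-chromen-2-yl]-2,4,6-trihydroxybenzene-1,3-dicarbaldehyde (CNP0551232.1) | CC(C)CC(=O)c1c(O)cc2c(c1O)C[C@@H](C(C)C)[C@H](c1c(O)c(C=O)c(O)c(C=O)c1O)O2 | target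

**Step count and risks**

Total: 10 steps. Longest linear sequence: 9 steps (4 → 7 → 8 → 10 → 13 → 15 → 16 → 17 → 19 → 20).

The three steps most likely to fail:

1. Step 6. The pyran ring may close through a chelated ortho oxygen instead of the para oxygen, giving the 8-acyl chromene, and the retro-6π/6π equilibrium could redistribute the two isomers on heating. The hindered α-branched enal may also condense slowly or suffer conjugate attack. The fallback enforces the closure with protecting groups and a different mediator. It sets out from 3: alkylation of the most acidic para hydroxyl (MOMCl, i-Pr2NEt, CH2Cl2, 0 °C) would give 1-[2,6-dihydroxy-4-(methoxymethoxy)phenyl]-3-methylbutan-1-one F1. Benzylation of both chelated hydroxyls (BnBr, K2CO3, DMF, 60 °C) would give 1-[2,6-bis(benzyloxy)-4-(methoxymethoxy)phenyl]-3-methylbutan-1-one F2, and HCl in MeOH would remove the acetal to give 1-[2,6-bis(benzyloxy)-4-hydroxyphenyl]-3-methylbutan-1-one F3, a phenol with a single oxygen available for closure. Condensation of this phenol with 13 mediated by phenylboronic acid (PhB(OH)2, EtCO2H cat., PhMe, reflux, Dean–Stark) passes through a 1,3,2-benzodioxaborin and the same quinone methide/oxa-6π closure, and comes back to the route at 16.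

2. Step 8. The substrate is racemic and carries a bulky aryl group next to the alkene, so the catalyst may not override the substrate bias in the mismatched enantiomer; slow turnover or poor facial selectivity there would lower the enantiomeric purity at C3. The fallback gives up catalyst control and resolves. From 16, hydrogenation with achiral [Ir(cod)(PCy3)(py)]PF6 (H2, CH2Cl2) should add hydrogen anti to the C2 aryl group and give the racemic cis-chroman bis-acetal F4. The conditions of step 9 should convert this into the racemic trans dialdehyde F5, whose enantiomers are separated by preparative chromatography on a chiral stationary phase. The (2R,3S) enantiomer is 19, where the route is rejoined.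

3. Step 9. Ionisation of C2–O1 may be slow because the methoxy groups of the hexasubstituted ring B are twisted out of conjugation. The benzylic cation may instead lose the C3 proton, and re-addition would erode the C3 configuration; acetals or benzyl ethers may also be lost prematurely to the Lewis acid. The fallback moves the equilibration to the last stage and uses a quinone methide instead of a cation. From 17, aqueous HCl in THF alone would hydrolyse the acetals to the (3S)-bis(benzyloxy) dialdehyde as both C2 epimers F6. BCl3 and pentamethylbenzene under the conditions of step 10 would then give the fully deprotected (3S)-chroman as both C2 epimers F7. Warming this in a weakly basic buffer (NaOAc, MeCN–H2O, 50 °C) should open O1–C2 through the ortho-quinone methide of the free ring B phenol, the way 2-arylchromans with free B-ring hydroxyls epimerise at C2, and re-closure should converge on the trans isomer 20. Because the C5 hydroxyl is free in this variant, re-closure to the 8-acyl isomer has to be watched for.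

Further compounds
F1 | step 6 | 1-[2,6-dihydroxy-4-(methoxymethoxy)phenyl]-3-methylbutan-1-one | CC(C)CC(=O)c1c(O)cc(OCOC)cc1O
F2 | step 6 | 1-[2,6-bis(benzyloxy)-4-(methoxymethoxy)phenyl]-3-methylbutan-1-one | CC(C)CC(=O)c1c(OCc2ccccc2)cc(OCOC)cc1OCc1ccccc1
F3 | step 6 | 1-[2,6-bis(benzyloxy)-4-hydroxyphenyl]-3-methylbutan-1-one | CC(C)CC(=O)c1c(OCc2ccccc2)cc(O)cc1OCc1ccccc1
F4 | step 8 | racemic cis-1-[5,7-bis(benzyloxy)-2-Ar-3-(propan-2-yl)-3,4-dihydro-2H-chromen-6-yl]-3-methylbutan-1-one (2S,3S enantiomer drawn) | CC(C)CC(=O)c1c(OCc3ccccc3)cc2c(c1OCc1ccccc1)C[C@@H](C(C)C)[C@@H](c1c(OC)c(C3OCC(C)(C)CO3)c(OC)c(C3OCC(C)(C)CO3)c1OC)O2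
F5 | step 8 | racemic trans dialdehyde, the racemate of 19 (2R,3S enantiomer drawn) | CC(C)CC(=O)c1c(OCc3ccccc3)cc2c(c1OCc1ccccc1)C[C@@H](C(C)C)[C@H](c1c(OC)c(C=O)c(OC)c(C=O)c1OC)O2
F6 | step 9 | 5-[(3S)-5,7-bis(benzyloxy)-6-(3-methylbutanoyl)-3-(propan-2-yl)-3,4-dihydro-2H-chromen-2-yl]-2,4,6-trimethoxybenzene-1,3-dicarbaldehyde, both C2 epimers | CC(C)CC(=O)c1c(OCc3ccccc3)cc2c(c1OCc1ccccc1)C[C@@H](C(C)C)C(c1c(OC)c(C=O)c(OC)c(C=O)c1OC)O2
F7 | step 9 | 5-[(3S)-5,7-dihydroxy-6-(3-methylbutanoyl)-3-(propan-2-yl)-3,4-dihydro-2H-chromen-2-yl]-2,4,6-trihydroxybenzene-1,3-dicarbaldehyde, both C2 epimers | CC(C)CC(=O)c1c(O)cc2c(c1O)C[C@@H](C(C)C)C(c1c(O)c(C=O)c(O)c(C=O)c1O)O2
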